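If the flask is read later than any earlier run, its curve can be replaced by a mean: k̄, the natural logarithm of substrate charged over substrate left, divided by the time. This is a mean pseudo-first-order constant. The fraction of the charged substrate left is then exp(−k̄t), with t the time.

all flasks: gas phase 150 mM (held)
- Wednesday's: substrate 0.27 M; catalyst 1.7 mol%; run made earlier
- Monday's: substrate 0.27 M; catalyst 3.8 mol%; run made earlier
- Sunday's: substrate 0.41 M; catalyst 2.5 mol%; run made earlier
- flask: substrate 0.27 M; catalyst 2.5 mol%; time 40 min

- Wednesday's (time / min: target / %, idle complex B / %): 8.00: 28.9, 0.5; 15.0: 47.0, 0.2; 25.0: 62.6, 0.5; 30.0: 69.1, 0.3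
- Monday's (time / min: target / %, idle complex B / %): 4.00: 28.6, 0.7; 12.0: 64.1, 0.2; 20.0: 80.9, 0.9; 30.0: 91.1, 1.4
- Sunday's (time / min: target / %, idle complex B / %): 2.50: 16.0, 0; 6.00: 39.7, 0.9; 15.0: 67.6, 1.7; 30.0: 86.9, 1.3

(standard deviation of a reading: 0.5 percentage points)

- what is said of target includes idle complex B
- at the start none of the gas is dissolved
- steps that have been proposed: gas phase <-> dissolved gas; substrate + dissolved gas + catalyst -> catalyst + target; dissolved gas + catalyst <-> idle complex A; catalyst + target <-> idle complex B

- the target and idle complex B together standing at 40 min, as a percentage of the substrate charged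
- concentration of dissolved gas in solution at 40 min, in percent of saturation

**Which runs bear on the flask?** Wednesday's and Monday's, which share its substrate and gas and lie either side of its 2.5 mol% loading. Sunday's has that loading, but at 0.41 M substrate, so I set it aside.

**What are their means?** At 30.0 min, Wednesday's run gives 0.0391 min⁻¹ and Monday's 0.0806 min⁻¹. Interpolating straight in loading gives the flask k̄ = 0.0550 min⁻¹.

**Your answer?** At 40 min, that puts target at 88.9%.

**But does the mean hold still?** No. Wednesday's run reads 0.0423 min⁻¹ at 15.0 min, higher than at its last reading, a ratio of 0.925.

**What does that cost?** Multiplying k̄ by that whole ratio gives 86.9%, so I commit to the span between, 2 percentage points wide.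

**And the dissolved gas?** k̄ does not speak to it, so I give no number of my own.

The forecast says 88% for the first question, on the ground “Product inhibition lowers the late rate”, and 98.5% for the dissolved gas.

The flask gives 87.7% and 99.0%.

    gas phase ⇌ dissolved gas, rate k1*(csat - [dissolved gas]) (kL = 0.0181 s⁻¹)
    substrate + dissolved gas + catalyst → catalyst + target (k = 1.82 M⁻² s⁻¹)
    dissolved gas + catalyst ⇌ idle complex A, settled at all times (K = 3.05 M⁻¹)
    catalyst + target ⇌ idle complex B (K = 4.00 M⁻¹, k = 0.0181 M⁻¹ s⁻¹)

The flask's own k̄ at 40 min is 0.0525 min⁻¹, below the interpolated 0.0550 min⁻¹. At 40.0 min in the flask, the relaxation half-life between catalyst + free target and idle complex B, 1.31 min by that step alone with both ways together, is shorter than the substrate's 15 min half-life by its productive step, and idle complex B holds 38.8% of the catalyst charged, against 5.51% at 4.00 min. For the neighbour flask read at 10 min, the interpolated k̄ gives 42.3%, while that flask holds 45.2%, a mean of 0.0601 min⁻¹.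

The readings were generated by integration for substances that don't exist; noise was put on by code.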